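## Retrosynthetic overview
1. The target comes from its tris-TBS ether by global fluoride desilylation. The (Z)-C8=C9 alkene comes from a Wittig union of a C1–C8 arylalkyl phosphonium salt (fragment 1) with (S)-3-silyloxynonanal (fragment 2).
2. Fragment 2 comes from ozonolysis of O-TBS (S)-dec-1-en-4-ol. Its C10–C11 bond and the only stereocentre are made in the key step, an intermolecular asymmetric carbonyl allylation of heptanal (Brown allylboration).
3. Fragment 1 comes from copper-catalysed coupling of 3,5-dimethoxyphenylmagnesium bromide with 1,8-dibromooctane, an early OMe-to-OTBS exchange, then PPh3.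
4. No ring is formed. The resorcinol ring is bought intact as 1-bromo-3,5-dimethoxybenzene.

Assumption: the SMILES descriptor is read as (11S) (OH > C10 > C12 > H), the mirror image of the ricinoleate carbinol, and the alkene as (8Z). The chain is numbered from the benzylic carbon. TBS = tert-butyldimethylsilyl, Ipc = isopinocampheyl.

## Route

Step 1
Reactants: 1 1-bromo-3,5-dimethoxybenzene; 2 1,8-dibromooctane
Product: 4 1-(8-bromooctyl)-3,5-dimethoxybenzene, via 3,5-dimethoxyphenylmagnesium bromide 3 (not isolated)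
Conditions: 1, Mg, I2 (cat.), THF, reflux, 2 h; then cannulated slowly into 2 (3 equiv), Li2CuCl4 (5 mol %), THF, −10 °C to rt, 12 h; surplus 2 distilled off
Reagents that add atoms: none
Why: In this Kochi copper-catalysed Grignard–alkyl bromide cross-coupling, inverse addition into excess dibromide keeps the reaction at mono-arylation, and the methyl ethers are inert to the Grignard reagent.

Step 2
Reactants: 4 1-(8-bromooctyl)-3,5-dimethoxybenzene
Product: 6 5-(8-bromooctyl)benzene-1,3-diol, via bis(dibromoboryl) ether 5 (not isolated)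
Conditions: BBr3 (3 equiv), CH2Cl2, −78 °C to rt, 12 h; then ice/H2O
Reagents that add atoms: none
Why: BBr3 aryl methyl ether cleavage is done now, when the only other function is a primary bromide that BBr3 leaves alone, so the later alkene and carbinol never meet a strong Lewis acid.

Step 3
Reactants: 6 5-(8-bromooctyl)benzene-1,3-diol
Product: 7 1-(8-bromooctyl)-3,5-bis(tert-butyldimethylsilyloxy)benzene
Conditions: TBSCl (2.4 equiv), imidazole (5 equiv), CH2Cl2/DMF 4:1, 0 °C to rt, 3 h
Reagents that add atoms: tert-butyldimethylsilyl chloride (TBSCl), CC(C)(C)[Si](C)(C)Cl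
Why: Imidazole-promoted silylation (Corey protocol) of phenols is far faster than N-alkylation of imidazole by the primary bromide, and it installs groups that fluoride removes at the end.

Step 4
Reactants: 7 1-(8-bromooctyl)-3,5-bis(tert-butyldimethylsilyloxy)benzene
Product: 8 {8-[3,5-bis(tert-butyldimethylsilyloxy)phenyl]octyl}triphenylphosphonium bromide
Conditions: PPh3 (1.5 equiv), MeCN, reflux, 48 h; silica plug (CH2Cl2/MeOH); dried by toluene azeotrope
Reagents that add atoms: triphenylphosphine, c1ccc(cc1)P(c1ccccc1)c1ccccc1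
Why: SN2 quaternisation of PPh3 by an unhindered primary bromide runs under neutral conditions that aryl silyl ethers tolerate.

Step 5 (key step)
Reactants: 9 heptanal; 10 allylmagnesium bromide; 11 (+)-B-methoxydiisopinocampheylborane [(+)-Ipc2BOMe, the enantiomer made from (−)-α-pinene]
Product: 14 (S)-dec-1-en-4-ol, via (+)-B-allyldiisopinocampheylborane 12 (not isolated), via Ipc2B borinate ester 13 (not isolated)
Conditions: 11 (1.2 equiv), 10 (1.15 equiv, 1 M in Et2O), Et2O, −78 °C to rt, 1 h; cool to −78 °C, add 9 (1.0 equiv), 3 h; then 3 M NaOH, 30% H2O2, 0 °C to rt, 6 h; chromatography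
Reagents that add atoms: none
Why: In the Brown asymmetric allylboration, the chair Zimmerman–Traxler transition state of the (−)-α-pinene-derived reagent delivers allyl to the Re face of the n-alkanal and gives the (S)-carbinol in about 94–96% ee, mirroring the known (R)-selectivity of the (+)-α-pinene-derived reagent.

Step 6
Reactants: 14 (S)-dec-1-en-4-ol
Product: 15 (S)-tert-butyl(dec-1-en-4-yloxy)dimethylsilane
Conditions: TBSCl (1.3 equiv), imidazole (2.6 equiv), DMF, rt, 12 h
Reagents that add atoms: tert-butyldimethylsilyl chloride (TBSCl), CC(C)(C)[Si](C)(C)Cl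
Why: Standard Corey silylation of a secondary alcohol breaks no C–O bond, so the configuration is retained, and any trace of isopinocampheol is removed here because its silyl ether elutes separately.

Step 7
Reactants: 15 (S)-tert-butyl(dec-1-en-4-yloxy)dimethylsilane
Product: 17 (S)-3-(tert-butyldimethylsilyloxy)nonanal, via secondary ozonide 16 (not isolated)
Conditions: O3, CH2Cl2, −78 °C until pale blue, Ar purge; PPh3 (1.1 equiv), −78 °C to rt, 2 h; short silica column, used within a day
Reagents that add atoms: ozone, [O-][O+]=O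
Why: Criegee ozonolysis of the only alkene with a neutral reductive work-up gives the β-silyloxy aldehyde without acid or base, so neither elimination nor loss of the β-stereocentre can occur.

Step 8
Reactants: 8 {8-[3,5-bis(tert-butyldimethylsilyloxy)phenyl]octyl}triphenylphosphonium bromide; 17 (S)-3-(tert-butyldimethylsilyloxy)nonanal
Product: 19 5-[(8Z,11S)-11-(tert-butyldimethylsilyloxy)heptadec-8-en-1-yl]-1,3-bis(tert-butyldimethylsilyloxy)benzene, via phosphorus ylide 18 (not isolated)
Conditions: 8 (1.25 equiv), NaN(SiMe3)2 (1.2 equiv), THF, 0 °C, 45 min; cool to −78 °C, add 17 (1.0 equiv) in THF; −78 °C to rt over 4 h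
Reagents that add atoms: none
Why: A lithium-free Wittig olefination of a non-stabilised ylide with an aliphatic aldehyde proceeds under kinetic control through the cis-oxaphosphetane (Z:E about 95:5 or better), and addition at −78 °C outruns β-elimination, so C11 is untouched.

Step 9
Reactants: 19 5-[(8Z,11S)-11-(tert-butyldimethylsilyloxy)heptadec-8-en-1-yl]-1,3-bis(tert-butyldimethylsilyloxy)benzene
Product: 20 5-[(8Z,11S)-11-hydroxyheptadec-8-en-1-yl]benzene-1,3-diol (target)
Conditions: Bu4NF (6 equiv), AcOH (3 equiv), THF, Ar, 0 °C to rt, 16–24 h; pH 7 buffer work-up; chromatography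
Reagents that add atoms: none
Why: Fluoride-driven desilylation (Si–F bond formation) cleaves the two aryl ethers at once and the unhindered secondary ether within hours, AcOH supplies the protons so the air-sensitive resorcinolate does not persist, and neither the Z-alkene nor the C11–O bond is affected.

## Compound list
1 | 1-bromo-3,5-dimethoxybenzene | COc1cc(Br)cc(OC)c1 | starting material
2 | 1,8-dibromooctane | BrCCCCCCCCBr | starting material
3 | 3,5-dimethoxyphenylmagnesium bromide (formed in the flask) | COc1cc([Mg]Br)cc(OC)c1 | intermediate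
4 | 1-(8-bromooctyl)-3,5-dimethoxybenzene | COc1cc(CCCCCCCCBr)cc(OC)c1 | intermediate
5 | 1-(8-bromooctyl)-3,5-bis[(dibromoboryl)oxy]benzene (formed in the flask) | BrCCCCCCCCc1cc(OB(Br)Br)cc(OB(Br)Br)c1 | intermediate
6 | 5-(8-bromooctyl)benzene-1,3-diol | Oc1cc(O)cc(CCCCCCCCBr)c1 | intermediate
7 | 1-(8-bromooctyl)-3,5-bis(tert-butyldimethylsilyloxy)benzene | CC(C)(C)[Si](C)(C)Oc1cc(CCCCCCCCBr)cc(O[Si](C)(C)C(C)(C)C)c1 | intermediate
8 | {8-[3,5-bis(tert-butyldimethylsilyloxy)phenyl]octyl}triphenylphosphonium bromide | CC(C)(C)[Si](C)(C)Oc1cc(CCCCCCCC[P+](c2ccccc2)(c2ccccc2)c2ccccc2)cc(O[Si](C)(C)C(C)(C)C)c1.[Br-] | intermediate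
9 | heptanal | CCCCCCC=O | starting material
10 | allylmagnesium bromide | C=CC[Mg]Br | starting material
11 | (+)-B-methoxydiisopinocampheylborane, from (−)-α-pinene | COB([C@H]1C[C@H]2C[C@@H]([C@@H]1C)C2(C)C)[C@H]1C[C@H]2C[C@@H]([C@@H]1C)C2(C)C | starting material
12 | (+)-B-allyldiisopinocampheylborane (formed in the flask) | C=CCB([C@H]1C[C@H]2C[C@@H]([C@@H]1C)C2(C)C)[C@H]1C[C@H]2C[C@@H]([C@@H]1C)C2(C)C | intermediate
13 | (S)-dec-1-en-4-yl diisopinocampheylborinate (formed in the flask) | CCCCCC[C@H](OB([C@H]1C[C@H]2C[C@@H]([C@@H]1C)C2(C)C)[C@H]1C[C@H]2C[C@@H]([C@@H]1C)C2(C)C)CC=C | intermediate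
14 | (S)-dec-1-en-4-ol | CCCCCC[C@H](O)CC=C | intermediate
15 | (S)-tert-butyl(dec-1-en-4-yloxy)dimethylsilane | CCCCCC[C@H](O[Si](C)(C)C(C)(C)C)CC=C | intermediate
16 | 3-[(S)-2-(tert-butyldimethylsilyloxy)octyl]-1,2,4-trioxolane, both epimers at the ring carbon (formed in the flask) | CCCCCC[C@H](O[Si](C)(C)C(C)(C)C)CC1OCOO1 | intermediate
17 | (S)-3-(tert-butyldimethylsilyloxy)nonanal | CCCCCC[C@H](O[Si](C)(C)C(C)(C)C)CC=O | intermediate
18 | {8-[3,5-bis(tert-butyldimethylsilyloxy)phenyl]octylidene}triphenylphosphorane (formed in the flask) | CC(C)(C)[Si](C)(C)Oc1cc(CCCCCCCC=P(c2ccccc2)(c2ccccc2)c2ccccc2)cc(O[Si](C)(C)C(C)(C)C)c1 | intermediate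
19 | 5-[(8Z,11S)-11-(tert-butyldimethylsilyloxy)heptadec-8-en-1-yl]-1,3-bis(tert-butyldimethylsilyloxy)benzene | CCCCCC[C@H](O[Si](C)(C)C(C)(C)C)C/C=C\CCCCCCCc1cc(O[Si](C)(C)C(C)(C)C)cc(O[Si](C)(C)C(C)(C)C)c1 | intermediate
20 | 5-[(8Z,11S)-11-hydroxyheptadec-8-en-1-yl]benzene-1,3-diol | CCCCCC[C@H](O)C/C=C\CCCCCCCc1cc(O)cc(O)c1 | target

## Step count and risks
Total steps: 9. Longest linear sequence: 6 (steps 1, 2, 3, 4, 8, 9). The other branch has 5 (steps 5, 6, 7, 8, 9).

**Step 1. Risk:** sluggish aryl Grignard coupling, biaryl formation and double arylation.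
The fallback sets out from 1 and comes back at 4. Sonogashira coupling of 1 with oct-7-yn-1-ol (PdCl2(PPh3)2, CuI, Et3N, 70 °C) gives 8-(3,5-dimethoxyphenyl)oct-7-yn-1-ol F1. Hydrogenation (H2, Pd/C, EtOAc) gives 8-(3,5-dimethoxyphenyl)octan-1-ol F2. Appel bromination (CBr4, PPh3, CH2Cl2, 0 °C) then delivers 4. No statistical step remains.

**Step 5. Risk:** ee below the level needed for a single enantiomer (check by Mosher ester or chiral GC on 14), and isopinocampheol co-eluting with 14.
The fallback sets out from 9 and comes back at 14.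
- Corey–Chaykovsky methylenation of 9 (trimethylsulfonium iodide, NaH, DMSO/THF) gives racemic 2-hexyloxirane F3.
- Hydrolytic kinetic resolution uses (S,S)-(salen)Co(OAc) at 0.5 mol % with 0.55 equiv H2O. Here salen is N,N′-bis(3,5-di-tert-butylsalicylidene)cyclohexane-1,2-diaminate and the cobalt is trivalent. It leaves (S)-2-hexyloxirane F4 in over 99% ee, which is distilled from the diol.
- CH2=CHMgBr with CuI (10 mol %) in THF at −30 °C opens F4 at the terminal carbon without touching the stereocentre and gives 14.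

**Step 8. Risk:** loss of silanol from 17 by E1cB under the basic ylide, or an eroded Z:E ratio. A minor E isomer can be removed on AgNO3-impregnated silica.
The fallback sets out from 7 and 17 and comes back at 19, with the roles of the partners reversed.
- Bromide 7 is oxidised with Me3NO in DMSO at rt (Ganem oxidation) to 8-[3,5-bis(tert-butyldimethylsilyloxy)phenyl]octanal F5.
- Aldehyde 17 is reduced (NaBH4, MeOH, 0 °C) to (S)-3-(tert-butyldimethylsilyloxy)nonan-1-ol F6.
- F6 is converted (I2, PPh3, imidazole, CH2Cl2) to (S)-tert-butyl[(1-iodononan-3-yl)oxy]dimethylsilane F7.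
- F7 is heated with PPh3 in MeCN to give [(S)-3-(tert-butyldimethylsilyloxy)nonyl]triphenylphosphonium iodide F8.
- NaN(SiMe3)2 in THF gives [(S)-3-(tert-butyldimethylsilyloxy)nonylidene]triphenylphosphorane F9, which reacts with F5 at −78 °C to give 19.

In this pairing the carbonyl partner has no β-leaving group, and the silyloxy group is γ to the ylide carbon.

## Further compounds
F1 | step 1 | 8-(3,5-dimethoxyphenyl)oct-7-yn-1-ol | COc1cc(C#CCCCCCCO)cc(OC)c1
F2 | step 1 | 8-(3,5-dimethoxyphenyl)octan-1-ol | COc1cc(CCCCCCCCO)cc(OC)c1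
F3 | step 5 | racemic 2-hexyloxirane | CCCCCCC1CO1
F4 | step 5 | (S)-2-hexyloxirane | CCCCCC[C@H]1CO1
F5 | step 8 | 8-[3,5-bis(tert-butyldimethylsilyloxy)phenyl]octanal | CC(C)(C)[Si](C)(C)Oc1cc(CCCCCCCC=O)cc(O[Si](C)(C)C(C)(C)C)c1
F6 | step 8 | (S)-3-(tert-butyldimethylsilyloxy)nonan-1-ol | CCCCCC[C@H](O[Si](C)(C)C(C)(C)C)CCO
F7 | step 8 | (S)-tert-butyl[(1-iodononan-3-yl)oxy]dimethylsilane | CCCCCC[C@H](O[Si](C)(C)C(C)(C)C)CCI
F8 | step 8 | [(S)-3-(tert-butyldimethylsilyloxy)nonyl]triphenylphosphonium iodide | CCCCCC[C@H](O[Si](C)(C)C(C)(C)C)CC[P+](c1ccccc1)(c1ccccc1)c1ccccc1.[I-]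
F9 | step 8 | [(S)-3-(tert-butyldimethylsilyloxy)nonylidene]triphenylphosphorane | CCCCCC[C@H](O[Si](C)(C)C(C)(C)C)CC=P(c1ccccc1)(c1ccccc1)c1ccccc1
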